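Numbering (germacrane): C1=C10 enoate with ester carbon C14; C2–C3 oxirane; C4=C5 with methyl C15; C6 lactone carbinol; C7; C8 acyloxy; C9 hydroxy; C11=C13 methylene; C12 lactone carbonyl.
Enabling feature: the C8/C9 oxygen pair lies across the ten-membered ring from C2–C5, so bonding C1 to C6 gives a C1–C6 cyclohexene (C4=C5, oxygens on C2 and C3) whose C6 carbinol carries cis alkenyl groups on C6 and C1, an oxy-Cope retron.
Retrosynthesis cuts, in order: C2–O of the oxirane, C11=C13, the O6–C12 lactone bond, the C6–H bond together with the C8 ester (back to a C6 ketone), C7–C11, then C8–C9 with C1–C6 restored, then C6–C7, C1–C10 and C4–C15 back to a quinic acid enone.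
Forward: quinic acid supplies the six-membered ring with trans oxygens on C2 and C3; the C1 arm, the C6 alkynyl carbinol and two enol ethers are added; the rearrangement opens the six-ring to the ten-ring; the γ-lactone and then the oxirane close last.
Stereochemistry: C3 from quinic acid; C2 from quinic acid in the epimeric form (so that both alkenyl groups can enter trans to it) and inverted when the oxirane closes; C1 by trans alkylation and C6 by axial alkynylation; C8 and C9 from the chair; C7 by alkylation anti to O8; the C6 carbinol by 1,3-anti hydride delivery; the side chain by Sharpless epoxidation.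
Key step: step 13

Remark: ring carbons of all intermediates carry the numbers of the germacrane carbons they become (quinic acid C1 to C6 = C6, C5, C4, C3, C2, C1); (E)-2-methylbut-2-en-1-ol is taken as commercial, and D-(−)-tartrate is taken to give the (2R,3R)-epoxy alcohol as with other (E)-allylic alcohols.

Step 1
Reactants: 1 (−)-quinic acid
Product: 2 quinic acid acetonide lactone (acetonide on O4 and O3, γ-lactone from the C6 carboxyl to O2, free C6 hydroxyl)
Conditions: 2,2-dimethoxypropane, TsOH·H2O (cat.), acetone, reflux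
Reagents that add atoms: 2,2-dimethoxypropane, COC(C)(C)OC
Why: Acid-catalysed ketal exchange protects the cis C4/C3 diol as the acetonide while the carboxyl group lactonises onto the cis C2 hydroxyl (acetonide formation with lactonisation), so that only the tertiary C6 hydroxyl stays free.

Step 2
Reactants: 2 quinic acid acetonide lactone
Product: 3 acetonide triol (C6 carrying OH and CH2OH, free C2 hydroxyl)
Conditions: NaBH4, EtOH, 0 °C to rt
Reagents that add atoms: none
Why: Borohydride reduction of the strained α-hydroxy lactone (ester reduction) opens the bicycle to the C6 hydroxymethyl carbinol and the C2 alcohol without touching the ketal.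

Step 3
Reactants: 3 acetonide triol
Product: 4 (3R,4S,5R)-5-hydroxy-3,4-(isopropylidenedioxy)cyclohexan-1-one (C6 ketone, C2 hydroxyl)
Conditions: NaIO4, THF/pH 7 buffer, 0 °C
Reagents that add atoms: none
Why: Periodate glycol cleavage of the tertiary/primary 1,2-diol excises the former carboxyl carbon as formaldehyde and leaves the C6 ketone.

Step 4
Reactants: 4 hydroxy ketone
Product: 5 C2 triethylsilyl ether of 4
Conditions: Et3SiCl, imidazole, DMF, 0 °C
Reagents that add atoms: chlorotriethylsilane, CC[Si](Cl)(CC)CC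
Why: Silyl ether formation on the only hydroxyl turns O2 into a poor leaving group for the coming elimination and into a group that can later be removed beside tert-butyldimethylsilyl ethers.

Step 5
Reactants: 5 silyloxy ketone
Product: 7 (4R,5R)-4-(tert-butyldimethylsilyloxy)-5-(triethylsilyloxy)cyclohex-2-en-1-one (C6 ketone, C4=C5, O3 and O2 trans), via hydroxy enone 6 (not isolated)
Conditions: DBU, CH2Cl2, 0 °C; then tBuMe2SiCl, imidazole, 0 °C to rt
Reagents that add atoms: tert-butylchlorodimethylsilane, CC(C)(C)[Si](C)(C)Cl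
Why: E1cB β-elimination from the C5 enolate expels the pseudoaxial ketal oxygen on C4, which is aligned with the enolate, and not the equatorial C2 silyloxy group, and silylation in the same flask caps the freed C3 hydroxyl before the neighbouring silyl group can migrate.

Step 6
Reactants: 7 bis-silyloxy enone
Product: 8 trimethylsilyl enol ether (C6 OSiMe3, C5=C6, new C4 methyl trans to O3)
Conditions: Me2CuLi, Me3SiCl, THF, −78 °C
Reagents that add atoms: lithium dimethylcuprate, [Li+].C[Cu-]C; chlorotrimethylsilane, C[Si](C)(C)Cl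
Why: Cuprate conjugate addition places the C15 methyl on C4 anti to the C3 silyloxy group and the enolate is trapped regiospecifically as its silyl ether, the new C4 centre being erased in the next step.

Step 7
Reactants: 8 trimethylsilyl enol ether
Product: 9 (4R,5R)-4-(tert-butyldimethylsilyloxy)-3-methyl-5-(triethylsilyloxy)cyclohex-2-en-1-one (C6 ketone, C4=C5 bearing C15)
Conditions: Pd(OAc)2 (1.1 equiv), MeCN, rt
Reagents that add atoms: none
Why: Saegusa–Ito oxidation converts the silyl enol ether through a palladium enolate and β-hydride elimination into the C4=C5 enone, now carrying the methyl group.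

Step 8
Reactants: 9 methyl enone
Product: 10 keto ester (9 with CH2CO2Me on C1, trans to O2 and cis to O3)
Conditions: LiN(iPr)2, THF, −78 °C; BrCH2CO2Me, DMPU, −78 to −40 °C
Reagents that add atoms: methyl bromoacetate, COC(=O)CBr
Why: Kinetic deprotonation at C1 and enolate alkylation should take place anti to the adjacent C2 silyloxy group, which sets C1 with the acetate arm trans to O2 and cis to O3 and leaves all three ring substituents equatorial.

Step 9
Reactants: 10 keto ester
Product: 11 alkynol (C6 ethynyl carbinol, ethynyl cis to the C1 arm, hydroxyl trans)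
Conditions: HC≡CMgBr, THF, −78 to −20 °C
Reagents that add atoms: ethynylmagnesium bromide, C#C[Mg]Br
Why: 1,2-Grignard addition of the small linear acetylide should follow the axial trajectory on the half-chair with the C1, C2 and C3 substituents equatorial, which sets C6 with the alkynyl group cis to the C1 arm and the hydroxyl trans, the ester being untouched at low temperature.

Step 10
Reactants: 11 alkynol
Product: 12 (E)-alkenylboronate (C6–C7H=C8H–B(pin))
Conditions: pinacolborane, Cp2Zr(H)Cl (10 mol %), Et3N (10 mol %), CH2Cl2, 40 °C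
Reagents that add atoms: pinacolborane, CC1(C)OBOC1(C)C
Why: Zirconium-catalysed syn hydroboration of the terminal alkyne (alkyne hydroboration) puts boron on the unhindered terminal carbon and gives the (E)-alkenylboronate.

Step 11
Reactants: 12 (E)-alkenylboronate; 13 4-methoxybenzyl alcohol
Product: 14 (E)-4-methoxybenzyl enol ether (C6–C7H=C8H–OPMB)
Conditions: Cu(OAc)2 (2 equiv), Et3N, 4 Å molecular sieves, excess 13, air, rt
Reagents that add atoms: none
Why: Chan–Lam oxidative C–O coupling transfers the alkenyl group from boron to the alcohol oxygen with retention of the (E) geometry under buffered conditions that spare the tertiary allylic alcohol.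

Step 12
Reactants: 14 (E)-enol ether
Product: 16 rearrangement substrate (C6 carbinol with (E)-CH=CH–OPMB; C1 bearing C(CO2Me)=CH–OSiMe2tBu with the silyloxy group cis to the ester and trans to C1), via dilithium enolate 15 (not isolated)
Conditions: LiN(iPr)2 (2.3 equiv), THF, −78 °C; HCO2Me, −78 to −30 °C; tBuMe2SiCl, −78 to 0 °C
Reagents that add atoms: methyl formate, COC=O; tert-butylchlorodimethylsilane, CC(C)(C)[Si](C)(C)Cl
Why: Claisen formylation of the ester enolate gives the formyl ester as its lithium chelate, and O-silylation of this U-shaped chelate (enolate silylation) fixes the enol silyl ether with oxygen cis to the ester and trans to C1 while the hindered tertiary alkoxide stays unsilylated.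

Step 13
Reactants: 16 rearrangement substrate
Product: 19 ten-membered ketone (C6 ketone, ring-cis C4=C5 and C1=C10, C8 OPMB, C9 OSiMe2tBu, C2 OSiEt3, C3 OSiMe2tBu), via potassium alkoxide 17 (not isolated), via potassium enolate 18 (not isolated)
Conditions: KH, 18-crown-6, THF, −20 to 0 °C; AcOH, −78 °C
Reagents that add atoms: none
Why: The C6 potassium alkoxide, freed from its counter-ion by the crown ether, triggers an anionic oxy-Cope [3,3]-sigmatropic shift of the C8=C7–C6–C1–C10=C9 diene in which C8–C9 forms while C1–C6 breaks, and the enolate is protonated cold to the C6 ketone. The closest known reaction is the anionic oxy-Cope ring expansion of cis-1,2-dialkenylcyclohexanols to cyclodec-5-enones. The ten-membered ring is not made by cyclisation but by four-carbon ring expansion: the new C8–C9 bond closes it through a six-centre chair transition state as the six-membered ring opens. C8 and C9 are set in that chair, where both enol ether oxygens are trans to the chain and therefore equatorial, which gives the 8,9-threo pair, and their absolute sense is relayed from C1 and C6. The step needs the chair with C2 axial on C1 so that C1=C10 forms with C2 cis to C9; this chair is the ground-state half-chair of 16 (C1 alkenyl group, O2, O3 and O6 equatorial, C6 vinyl group axial) and is further favoured because an equatorial C2 would clash with the C10 ester. Keeping the mixture at or below 0 °C and quenching at −78 °C should hold back loss of the C8 ether from the β-alkoxy enolate.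

Step 14
Reactants: 19 ten-membered ketone
Product: 20 allyl ester ketone (19 with CH2CO2CH2CH=CH2 on C7, anti to O8)
Conditions: LiN(SiMe3)2, THF, −78 °C; BrCH2CO2CH2CH=CH2, DMPU, −78 °C
Reagents that add atoms: allyl bromoacetate, C=CCOC(=O)CBr
Why: Kinetic enolisation can only occur toward C7, and alkylation of the lithium enolate with the bromoacetate (enolate alkylation) at −78 °C should take place anti to the C8 ether oxygen on the conformer that keeps H8 in the enolate plane, which sets C7 with the acetate arm anti to O8 before the β-alkoxy enolate can eliminate.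

Step 15
Reactants: 20 allyl ester ketone
Product: 21 β-hydroxy ketone (free C8 hydroxyl)
Conditions: DDQ, CH2Cl2/pH 7 buffer, 0 °C
Reagents that add atoms: none
Why: Oxidative cleavage of the 4-methoxybenzyl ether by DDQ through the benzylic oxocarbenium ion frees the C8 hydroxyl under buffered conditions that leave the silyl ethers, the allyl ester and the enone untouched.

Step 16
Reactants: 22 (E)-2-methylbut-2-en-1-ol
Product: 23 [(2R,3R)-2,3-dimethyloxiran-2-yl]methanol
Conditions: Ti(OiPr)4 (10 mol %), D-(−)-diisopropyl tartrate (12 mol %), tBuOOH, 4 Å molecular sieves, CH2Cl2, −20 °C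
Reagents that add atoms: tert-butyl hydroperoxide, CC(C)(C)OO
Why: Sharpless asymmetric epoxidation of the (E)-allylic alcohol with the D-(−)-tartrate ligand delivers oxygen to the alkene face that gives the (2R,3R)-epoxy alcohol and thereby sets both side-chain stereocentres.

Step 17
Reactants: 23 epoxy alcohol
Product: 24 (2S,3R)-2,3-dimethyloxirane-2-carbaldehyde
Conditions: Dess–Martin periodinane, pyridine, CH2Cl2, 0 °C; used as a solution
Reagents that add atoms: none
Why: Dess–Martin oxidation of the primary alcohol gives the aldehyde, whose quaternary α-carbon cannot epimerise.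

Step 18
Reactants: 21 β-hydroxy ketone; 24 epoxy aldehyde
Product: 25 hydroxy ester (C6 alcohol 1,3-anti to O8, C8 (2S,3R)-2,3-dimethyloxirane-2-carboxylate, C7 allyl acetate arm)
Conditions: 24 (5 equiv), SmI2 (30 mol %), THF, −10 °C
Reagents that add atoms: none
Why: Evans–Tishchenko reduction: the C8 hydroxyl adds to the aldehyde and the samarium-bound hemiacetal delivers its hydride to the C6 ketone within a chair-like six-membered transition state, which sets the C6 carbinol 1,3-anti to O8 and leaves the oxidised aldehyde as the C8 ester.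

Step 19
Reactants: 25 hydroxy ester
Product: 27 trans-fused γ-lactone (O6–C12, C11 methylene not yet present), via hydroxy acid 26 (not isolated)
Conditions: Pd(PPh3)4 (5 mol %), morpholine, THF, rt; then EDCI, DMAP, CH2Cl2, 0 °C
Reagents that add atoms: none
Why: Zerovalent palladium transfers the allyl group to morpholine (Tsuji–Trost deallylation) and carbodiimide activation then closes the liberated acid onto the only free hydroxyl at C6 (Steglich lactonisation), giving the trans-fused γ-lactone without change at C6 or C7.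

Step 20
Reactants: 27 γ-lactone
Product: 30 α-methylene lactone (C11=C13), via Mannich base 28 (not isolated), via ammonium iodide 29 (not isolated)
Conditions: LiN(iPr)2, THF, −78 °C; Me2N=CH2+ I−; then MeI, MeOH, rt; NaHCO3, CH2Cl2/H2O
Reagents that add atoms: N,N-dimethylmethyleneiminium iodide, C[N+](C)=C.[I-]
Why: The lactone lithium enolate is aminomethylated by the iminium salt and the Mannich base is N-methylated and eliminated under mild base (Mannich methylenation) to the C11=C13 methylene, the hindered C8 ester having no α-hydrogen.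

Step 21
Reactants: 30 α-methylene lactone
Product: 31 C2 alcohol
Conditions: HF·pyridine, pyridine, THF, 0 °C
Reagents that add atoms: none
Why: Pyridine-buffered HF cleaves the triethylsilyl ether much faster than the two secondary tert-butyldimethylsilyl ethers (selective desilylation) and exposes only the C2 hydroxyl.

Step 22
Reactants: 31 C2 alcohol
Product: 32 C2 mesylate
Conditions: MeSO2Cl, Et3N, CH2Cl2, −20 °C
Reagents that add atoms: methanesulfonyl chloride, CS(=O)(=O)Cl
Why: Sulfonylation through sulfene at low temperature converts the C2 hydroxyl with retention into the allylic mesylate, whose ionisation is retarded by the electron-poor enoate.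

Step 23
Reactants: 32 C2 mesylate
Product: 33 CNP0291485.6
Conditions: Bu4NF, THF, 0 °C
Reagents that add atoms: none
Why: Fluoride removes both tert-butyldimethylsilyl groups and the C3 alkoxide displaces the neighbouring mesylate in an intramolecular SN2 reaction (3-exo-tet oxirane closure) with inversion at C2, which gives the cis-oxirane beside the free C9 hydroxyl.

Compound list
1 | (−)-quinic acid, (1S,3R,4S,5R)-1,3,4,5-tetrahydroxycyclohexane-1-carboxylic acid | O[C@@]1(C(O)=O)C[C@@H](O)[C@@H](O)[C@H](O)C1 | starting material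
2 | quinic acid acetonide lactone (3,4-O-isopropylidene-1,5-quinide) | O[C@@]12C[C@H]3OC(C)(C)O[C@H]3[C@@H](C1)OC2=O | intermediate
3 | acetonide triol (C6 with OH and CH2OH, C2 hydroxyl, cis C4/C3 acetonide) | OC[C@]1(O)C[C@H]2OC(C)(C)O[C@H]2[C@H](O)C1 | intermediate
4 | (3R,4S,5R)-5-hydroxy-3,4-(isopropylidenedioxy)cyclohexan-1-one | O=C1C[C@H]2OC(C)(C)O[C@H]2[C@H](O)C1 | intermediate
5 | C2 triethylsilyl ether of 4 | O=C1C[C@H]2OC(C)(C)O[C@H]2[C@H](O[Si](CC)(CC)CC)C1 | intermediate
6 | (4R,5R)-4-hydroxy-5-(triethylsilyloxy)cyclohex-2-en-1-one | O=C1C=C[C@@H](O)[C@H](O[Si](CC)(CC)CC)C1 | intermediate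
7 | (4R,5R)-4-(tert-butyldimethylsilyloxy)-5-(triethylsilyloxy)cyclohex-2-en-1-one | O=C1C=C[C@@H](O[Si](C)(C)C(C)(C)C)[C@H](O[Si](CC)(CC)CC)C1 | intermediate
8 | trimethylsilyl enol ether (C6 OSiMe3, C5=C6, C4 methyl trans to O3) | C[Si](C)(C)OC1=C[C@H](C)[C@@H](O[Si](C)(C)C(C)(C)C)[C@H](O[Si](CC)(CC)CC)C1 | intermediate
9 | (4R,5R)-4-(tert-butyldimethylsilyloxy)-3-methyl-5-(triethylsilyloxy)cyclohex-2-en-1-one | O=C1C=C(C)[C@@H](O[Si](C)(C)C(C)(C)C)[C@H](O[Si](CC)(CC)CC)C1 | intermediate
10 | keto ester (CH2CO2Me on C1, trans to O2, cis to O3) | O=C1C=C(C)[C@@H](O[Si](C)(C)C(C)(C)C)[C@H](O[Si](CC)(CC)CC)[C@H]1CC(=O)OC | intermediate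
11 | alkynol (C6 ethynyl carbinol, ethynyl cis to the C1 arm) | C#C[C@@]1(O)C=C(C)[C@@H](O[Si](C)(C)C(C)(C)C)[C@H](O[Si](CC)(CC)CC)[C@H]1CC(=O)OC | intermediate
12 | (E)-alkenylboronate (C6–CH=CH–B(pin)) | CC1(C)OB(/C=C/[C@@]2(O)C=C(C)[C@@H](O[Si](C)(C)C(C)(C)C)[C@H](O[Si](CC)(CC)CC)[C@H]2CC(=O)OC)OC1(C)C | intermediate
13 | 4-methoxybenzyl alcohol | COc1ccc(CO)cc1 | starting material
14 | (E)-4-methoxybenzyl enol ether (C6–C7H=C8H–OPMB) | COc1ccc(CO/C=C/[C@@]2(O)C=C(C)[C@@H](O[Si](C)(C)C(C)(C)C)[C@H](O[Si](CC)(CC)CC)[C@H]2CC(=O)OC)cc1 | intermediate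
15 | dilithium salt (C6 alkoxide, chelated formyl ester enolate) | [Li+].[Li+].COc1ccc(CO/C=C/[C@@]2([O-])C=C(C)[C@@H](O[Si](C)(C)C(C)(C)C)[C@H](O[Si](CC)(CC)CC)[C@H]2/C(C(=O)OC)=C/[O-])cc1 | intermediate
16 | rearrangement substrate, cis-1,2-dialkenylcyclohexenol (C6: OH and (E)-CH=CH–OPMB; C1: C(CO2Me)=CH–OSiMe2tBu, silyloxy cis to ester; C2 OSiEt3; C3 OSiMe2tBu) | COc1ccc(CO/C=C/[C@@]2(O)C=C(C)[C@@H](O[Si](C)(C)C(C)(C)C)[C@H](O[Si](CC)(CC)CC)[C@H]2/C(C(=O)OC)=C/O[Si](C)(C)C(C)(C)C)cc1 | intermediate
17 | potassium alkoxide of 16 | [K+].COc1ccc(CO/C=C/[C@@]2([O-])C=C(C)[C@@H](O[Si](C)(C)C(C)(C)C)[C@H](O[Si](CC)(CC)CC)[C@H]2/C(C(=O)OC)=C/O[Si](C)(C)C(C)(C)C)cc1 | intermediate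
18 | ten-membered potassium enolate (C6=C7) | [K+].[O-]/C1=C\[C@H](OCc2ccc(OC)cc2)[C@@H](O[Si](C)(C)C(C)(C)C)/C(C(=O)OC)=C\[C@@H](O[Si](CC)(CC)CC)[C@H](O[Si](C)(C)C(C)(C)C)/C(C)=C\1 | intermediate
19 | ten-membered ketone (C6 ketone, ring-cis C4=C5 and C1=C10, C8 OPMB, C9 OSiMe2tBu, C2 OSiEt3, C3 OSiMe2tBu, C14 methyl ester) | O=C1/C=C(/C)[C@@H](O[Si](C)(C)C(C)(C)C)[C@H](O[Si](CC)(CC)CC)/C=C(/C(=O)OC)[C@H](O[Si](C)(C)C(C)(C)C)[C@@H](OCc2ccc(OC)cc2)C1 | intermediate
20 | allyl ester ketone (CH2CO2allyl on C7, anti to O8) | O=C1/C=C(/C)[C@@H](O[Si](C)(C)C(C)(C)C)[C@H](O[Si](CC)(CC)CC)/C=C(/C(=O)OC)[C@H](O[Si](C)(C)C(C)(C)C)[C@@H](OCc2ccc(OC)cc2)[C@H]1CC(=O)OCC=C | intermediate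
21 | β-hydroxy ketone (free C8 hydroxyl) | O=C1/C=C(/C)[C@@H](O[Si](C)(C)C(C)(C)C)[C@H](O[Si](CC)(CC)CC)/C=C(/C(=O)OC)[C@H](O[Si](C)(C)C(C)(C)C)[C@@H](O)[C@H]1CC(=O)OCC=C | intermediate
22 | (E)-2-methylbut-2-en-1-ol | C/C=C(\C)CO | starting material
23 | [(2R,3R)-2,3-dimethyloxiran-2-yl]methanol | OC[C@@]1(C)O[C@@H]1C | intermediate
24 | (2S,3R)-2,3-dimethyloxirane-2-carbaldehyde | O=C[C@@]1(C)O[C@@H]1C | intermediate
25 | hydroxy ester (C6 alcohol, C8 epoxy ester, C7 allyl acetate arm) | O[C@@H]1/C=C(/C)[C@@H](O[Si](C)(C)C(C)(C)C)[C@H](O[Si](CC)(CC)CC)/C=C(/C(=O)OC)[C@H](O[Si](C)(C)C(C)(C)C)[C@@H](OC(=O)[C@@]2(C)O[C@@H]2C)[C@H]1CC(=O)OCC=C | intermediate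
26 | hydroxy acid from 25 | O[C@@H]1/C=C(/C)[C@@H](O[Si](C)(C)C(C)(C)C)[C@H](O[Si](CC)(CC)CC)/C=C(/C(=O)OC)[C@H](O[Si](C)(C)C(C)(C)C)[C@@H](OC(=O)[C@@]2(C)O[C@@H]2C)[C@H]1CC(=O)O | intermediate
27 | trans-fused 6,12-γ-lactone | C1C(=O)O[C@@H]2/C=C(/C)[C@@H](O[Si](C)(C)C(C)(C)C)[C@H](O[Si](CC)(CC)CC)/C=C(/C(=O)OC)[C@H](O[Si](C)(C)C(C)(C)C)[C@@H](OC(=O)[C@@]3(C)O[C@@H]3C)[C@@H]12 | intermediate
28 | C11 dimethylaminomethyl lactone (C11 epimers) | CN(C)CC1C(=O)O[C@@H]2/C=C(/C)[C@@H](O[Si](C)(C)C(C)(C)C)[C@H](O[Si](CC)(CC)CC)/C=C(/C(=O)OC)[C@H](O[Si](C)(C)C(C)(C)C)[C@@H](OC(=O)[C@@]3(C)O[C@@H]3C)[C@@H]12 | intermediate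
29 | C11 trimethylammoniomethyl lactone iodide | [I-].C[N+](C)(C)CC1C(=O)O[C@@H]2/C=C(/C)[C@@H](O[Si](C)(C)C(C)(C)C)[C@H](O[Si](CC)(CC)CC)/C=C(/C(=O)OC)[C@H](O[Si](C)(C)C(C)(C)C)[C@@H](OC(=O)[C@@]3(C)O[C@@H]3C)[C@@H]12 | intermediate
30 | α-methylene lactone (C11=C13) | C=C1C(=O)O[C@@H]2/C=C(/C)[C@@H](O[Si](C)(C)C(C)(C)C)[C@H](O[Si](CC)(CC)CC)/C=C(/C(=O)OC)[C@H](O[Si](C)(C)C(C)(C)C)[C@@H](OC(=O)[C@@]3(C)O[C@@H]3C)[C@@H]12 | intermediate
31 | C2 alcohol | C=C1C(=O)O[C@@H]2/C=C(/C)[C@@H](O[Si](C)(C)C(C)(C)C)[C@H](O)/C=C(/C(=O)OC)[C@H](O[Si](C)(C)C(C)(C)C)[C@@H](OC(=O)[C@@]3(C)O[C@@H]3C)[C@@H]12 | intermediate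
32 | C2 mesylate | C=C1C(=O)O[C@@H]2/C=C(/C)[C@@H](O[Si](C)(C)C(C)(C)C)[C@H](OS(C)(=O)=O)/C=C(/C(=O)OC)[C@H](O[Si](C)(C)C(C)(C)C)[C@@H](OC(=O)[C@@]3(C)O[C@@H]3C)[C@@H]12 | intermediate
33 | CNP0291485.6 | C=C1C(=O)O[C@@H]2/C=C(/C)[C@H]3O[C@H]3/C=C(/C(=O)OC)[C@H](O)[C@@H](OC(=O)[C@@]3(C)O[C@@H]3C)[C@@H]12 | target

Total steps: 23. Longest linear sequence: 21 steps (steps 1–15 and 18–23).

Steps most likely to fail:

Step 13. The enolate released by the rearrangement may expel the C8 alkoxide, and the C6 alkoxide may instead attack the C14 ester before the shift occurs. The fallback runs the rearrangement without any anion. From 16 the tertiary hydroxyl is silylated with N-(trimethylsilyl)imidazole to the trimethylsilyl ether F1. Heating F1 in degassed o-dichlorobenzene (neutral siloxy-Cope shift through the same chair) should give the ten-membered trimethylsilyl enol ether F2. Mild hydrolysis (AcOH, THF/H2O, 0 °C) returns the route at ketone 19.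

Step 18. Hydride transfer from the hindered hemiacetal may be slow, so that retro-aldol opening of the β-hydroxy ketone or reductive opening of the epoxy aldehyde by divalent samarium competes. The fallback separates reduction and acylation. From 21 an Evans–Saksena reduction (Me4NBH(OAc)3, AcOH/MeCN, −30 °C; hydride delivered from the C8 hydroxyl, same 1,3-anti sense) gives the 6,8-anti diol F3. Allyl removal (Pd(PPh3)4, morpholine) and carbodiimide lactonisation onto the less hindered allylic C6 hydroxyl give the 8-hydroxy lactone F4. Yamaguchi esterification (2,4,6-trichlorobenzoyl chloride, Et3N, DMAP) with (2S,3R)-2,3-dimethyloxirane-2-carboxylic acid F5, made from 24 by Pinnick oxidation, returns the route at lactone 27.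

Step 23. Under basic fluoride the liberated C9 alkoxide may take over the neighbouring acyl group or add to the methylene lactone before the mixture is quenched. The fallback separates desilylation from ring closure. From mesylate 32 both silyl ethers are removed under acidic fluoride (HF·pyridine, THF, rt) to the 3,9-diol mesylate F6. The oxirane is then closed with DBU in CH2Cl2, which does not build up the C9 alkoxide, to give 33.

Further compounds
F1 | step 13 | trimethylsilyl ether of 16 | COc1ccc(CO/C=C/[C@@]2(O[Si](C)(C)C)C=C(C)[C@@H](O[Si](C)(C)C(C)(C)C)[C@H](O[Si](CC)(CC)CC)[C@H]2/C(C(=O)OC)=C/O[Si](C)(C)C(C)(C)C)cc1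
F2 | step 13 | ten-membered trimethylsilyl enol ether | C[Si](C)(C)O/C1=C\[C@H](OCc2ccc(OC)cc2)[C@@H](O[Si](C)(C)C(C)(C)C)/C(C(=O)OC)=C\[C@@H](O[Si](CC)(CC)CC)[C@H](O[Si](C)(C)C(C)(C)C)/C(C)=C\1
F3 | step 18 | 6,8-anti diol allyl ester | O[C@@H]1/C=C(/C)[C@@H](O[Si](C)(C)C(C)(C)C)[C@H](O[Si](CC)(CC)CC)/C=C(/C(=O)OC)[C@H](O[Si](C)(C)C(C)(C)C)[C@@H](O)[C@H]1CC(=O)OCC=C
F4 | step 18 | 8-hydroxy 6,12-γ-lactone | C1C(=O)O[C@@H]2/C=C(/C)[C@@H](O[Si](C)(C)C(C)(C)C)[C@H](O[Si](CC)(CC)CC)/C=C(/C(=O)OC)[C@H](O[Si](C)(C)C(C)(C)C)[C@@H](O)[C@@H]12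
F5 | step 18 | (2S,3R)-2,3-dimethyloxirane-2-carboxylic acid | OC(=O)[C@@]1(C)O[C@@H]1C
F6 | step 23 | 3,9-diol 2-mesylate | C=C1C(=O)O[C@@H]2/C=C(/C)[C@@H](O)[C@H](OS(C)(=O)=O)/C=C(/C(=O)OC)[C@H](O)[C@@H](OC(=O)[C@@]3(C)O[C@@H]3C)[C@@H]12
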